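**Plan**

Numbering: ring A is the cyclohexene, C1 (=C–CH2Ar), C2 (=C–CH3), C3H2, C4H2, C5HBr, C6 (quaternary); the chain runs C7H2–C8H2–C9HBr–C10(OH)CH3–C11H2–C12H2–C13H(O‑acyl)–C14(CH3)2Br.
Cuts, in retrosynthetic order: C14–Br (hydrobromination of an isopropenyl group), C9–Br (bromide opening of a 9,10‑epoxide), lactone C13–O (Mitsunobu), ArCH2–C1 (Negishi on an enol triflate), C8–C9 (B‑alkyl Suzuki), C6–C7 with C5–Br (bromonium‑induced 1,2‑vinyl shift), and last C2–C3 with C4–C5 of ring A (Diels–Alder).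
Enabling feature: in ring A the unsubstituted C3H2–C4H2 unit bridges C2 and C5, and C2–C1–C6–C5 is the carbon skeleton of ethyl isopropenyl ketone; as its 2‑silyloxydiene this unit takes up acrolein as an ethylene equivalent, the formyl helper being excised afterwards.
Forward order: ring A (steps 1–4), C1 carbinol, semipinacol shift (C6 quaternary centre and C5–Br), enol triflate, side chain, epoxide, arylmethyl group, macrolactone, then the two remaining C–Br bonds.
Stereochemistry: the catalyst‑controlled Diels–Alder step sets C2, a relay centre erased in step 7; it directs vinyl addition at C1, and the anti‑periplanar 1,2‑shift passes this on to C6 and C5. C9/C10 come from Shi epoxidation and SN2 opening, C13 from CBS reduction and Mitsunobu inversion.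

Key step: step 2

Assumption: the (S)‑configured oxazaborolidinium catalyst is taken to give the (5R)‑adduct 4 by analogy with its usual sense for enals and 2‑silyloxydienes; if the sense is opposite, the (R)‑catalyst is used and nothing else changes.

**Route**

Step 1
Reactants: 1 2-methylpent-1-en-3-one
Product: 2 (Z)-triisopropyl[(2-methylpenta-1,3-dien-3-yl)oxy]silane
Conditions: i-Pr3SiOTf, Et3N, CH2Cl2, 0 °C
Reagents that add atoms: triisopropylsilyl trifluoromethanesulfonate, CC(C)[Si](C(C)C)(C(C)C)OS(=O)(=O)C(F)(F)F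
Why: Soft enolisation of the ethyl ketone (silyl triflate/amine) should give the cross-conjugated 2-silyloxydiene as the (Z)-enol ether, so that the terminal methyl lies outside the s-cis diene.

Step 2
Reactants: 2 (Z)-triisopropyl[(2-methylpenta-1,3-dien-3-yl)oxy]silane; 3 acrolein
Product: 4 (1S,5R)-3,5-dimethyl-4-(triisopropylsilyloxy)cyclohex-3-ene-1-carbaldehyde
Conditions: (S)-3,3-diphenyl-1-(2-methylphenyl)tetrahydro-1H,3H-pyrrolo[1,2-c][1,3,2]oxazaborole (20 mol%), HN(SO2CF3)2 (20 mol%), CH2Cl2, −78 °C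
Reagents that add atoms: none
Why: This is a normal-electron-demand Diels–Alder reaction in which the enal, bound and LUMO-lowered by the chiral cationic oxazaborolidine, adds in a concerted asynchronous suprafacial [4+2] event to the s-cis 2-silyloxydiene and forms C2–C3 and C4–C5 of ring A (C5–C6 and C1–C2 of 4) at once. The closest known reaction type is the oxazaborolidinium-catalysed enantioselective Diels–Alder reaction of 2-(trialkylsilyloxy)-1,3-dienes with α,β-unsaturated aldehydes and acrylates. The six-membered carbocycle closes by intermolecular [4+2] cycloaddition, with no tether. The methyl-bearing centre (C2 of ring A, C5 of 4) is controlled by the catalyst-shielded enal face together with endo approach and the fixed (Z)-geometry of the enol ether; the formyl-bearing centre follows the endo rule and is deleted in step 3. The step needs regioselectivity (enal β-carbon to the enol-ether terminus, secured by the larger HOMO coefficient there and made irrelevant by the later decarbonylation), endo and enantiofacial selectivity (catalyst), and cycloaddition in preference to Mukaiyama–Michael addition (bulky silyl group, low temperature).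

Step 3
Reactants: 4 (1S,5R)-3,5-dimethyl-4-(triisopropylsilyloxy)cyclohex-3-ene-1-carbaldehyde
Product: 5 (R)-[(2,6-dimethylcyclohex-1-en-1-yl)oxy]triisopropylsilane
Conditions: RhCl(PPh3)3 (1.05 equiv), toluene, 110 °C
Reagents that add atoms: none
Why: Tsuji–Wilkinson decarbonylation (formyl C–H oxidative addition, CO extrusion, C–H reductive elimination) removes the activating group, and the silyl enol ether keeps the C2 centre away from any enolisable carbonyl.

Step 4
Reactants: 5 (R)-[(2,6-dimethylcyclohex-1-en-1-yl)oxy]triisopropylsilane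
Product: 6 (R)-2,6-dimethylcyclohex-2-en-1-one
Conditions: Pd(OAc)2 (1.1 equiv), MeCN/CH2Cl2, 40 °C
Reagents that add atoms: none
Why: Saegusa–Ito oxidation, in which the palladium enolate undergoes β-hydride elimination toward the ring CH2 (C5) to give the endocyclic enone under neutral conditions that leave the C2 centre untouched.

Step 5
Reactants: 6 (R)-2,6-dimethylcyclohex-2-en-1-one
Product: 7 (1R,6R)-1-ethenyl-2,6-dimethylcyclohex-2-en-1-ol
Conditions: CH2=CHMgBr, CeCl3, THF, −78 °C
Reagents that add atoms: vinylmagnesium bromide, C=C[Mg]Br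
Why: Cerium-mediated 1,2-addition (enolisation and conjugate addition suppressed), with the nucleophile expected to approach the carbonyl face anti to the adjacent pseudo-equatorial C2 methyl group, which sets the carbinol centre C1.

Step 6
Reactants: 7 (1R,6R)-1-ethenyl-2,6-dimethylcyclohex-2-en-1-ol
Product: 8 (2S,3S,6R)-3-bromo-2-ethenyl-2,6-dimethylcyclohexan-1-one
Conditions: NBS, NaHCO3, CH2Cl2, −20 °C → 0 °C
Reagents that add atoms: N-bromosuccinimide, O=C1CCC(=O)N1Br
Why: Halonium-induced semipinacol rearrangement of a tertiary allylic alcohol, in which the bromonium ion forms on the trisubstituted ring alkene anti to the pseudo-axial vinyl group and a suprafacial 1,2-vinyl shift from C1 to C6 follows, so that the quaternary centre C6 and C5–Br (trans to the migrated group, cis to methyl) are set stereospecifically from C1.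

Step 7
Reactants: 8 (2S,3S,6R)-3-bromo-2-ethenyl-2,6-dimethylcyclohexan-1-one
Product: 10 (5S,6S)-5-bromo-6-ethenyl-2,6-dimethylcyclohex-1-en-1-yl trifluoromethanesulfonate, via potassium enolate 9 (not isolated)
Conditions: KN(SiMe3)2, THF, −78 °C; then PhN(SO2CF3)2, −78 °C → 0 °C
Reagents that add atoms: N-phenylbis(trifluoromethanesulfonimide), O=S(=O)(N(c1ccccc1)S(=O)(=O)C(F)(F)F)C(F)(F)F
Why: Deprotonation by the non-nucleophilic amide at the only enolisable position (C2) and O-triflation give the tetrasubstituted enol triflate, which erases the C2 relay centre.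

Step 8
Reactants: 11 pent-4-ynoic acid
Product: 12 N-methoxy-N-methylpent-4-ynamide
Conditions: MeNHOMe·HCl, 1-ethyl-3-(3-dimethylaminopropyl)carbodiimide hydrochloride, Et3N, DMAP (cat.), CH2Cl2, rt
Reagents that add atoms: N,O-dimethylhydroxylamine hydrochloride, CNOC.Cl
Why: Carbodiimide-mediated amide coupling to the Weinreb amide.

Step 9
Reactants: 12 N-methoxy-N-methylpent-4-ynamide
Product: 13 2-methylhept-1-en-6-yn-3-one
Conditions: CH2=C(CH3)MgBr (2.2 equiv), THF, −20 °C; cold dilute HCl quench
Reagents that add atoms: isopropenylmagnesium bromide, CC(=C)[Mg]Br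
Why: Weinreb ketone synthesis, in which the chelated tetrahedral intermediate prevents over-addition and one equivalent of reagent is consumed by the alkyne C–H.

Step 10
Reactants: 13 2-methylhept-1-en-6-yn-3-one
Product: 14 (R)-2-methylhept-1-en-6-yn-3-ol
Conditions: (S)-1-methyl-3,3-diphenyltetrahydro-1H,3H-pyrrolo[1,2-c][1,3,2]oxazaborole (10 mol%), catecholborane, toluene, −78 °C
Reagents that add atoms: none
Why: Corey–Bakshi–Shibata reduction with the 2-propenyl group as the large substituent, so that hydride delivery should give the (R)-allylic alcohol.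

Step 11
Reactants: 14 (R)-2-methylhept-1-en-6-yn-3-ol
Product: 15 (R)-tert-butyldimethyl[(2-methylhept-1-en-6-yn-3-yl)oxy]silane
Conditions: t-BuMe2SiCl, imidazole, DMF, rt
Reagents that add atoms: tert-butyldimethylsilyl chloride, CC(C)(C)[Si](C)(C)Cl
Why: Standard silylation of the secondary alcohol.

Step 12
Reactants: 15 (R)-tert-butyldimethyl[(2-methylhept-1-en-6-yn-3-yl)oxy]silane
Product: 17 (R,E)-tert-butyl[(7-iodo-2,6-dimethylhepta-1,6-dien-3-yl)oxy]dimethylsilane, via alkenyldimethylalane 16 (not isolated)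
Conditions: AlMe3, Cp2ZrCl2 (20 mol%), CH2Cl2, 0 °C → rt; then I2, THF, −30 °C
Reagents that add atoms: trimethylaluminium, C[Al](C)C; iodine, II
Why: Zirconium-catalysed methylalumination (Negishi carboalumination) adds CH3 and Al syn across the terminal alkyne with aluminium at the terminus, and iodinolysis with retention gives the (E)-alkenyl iodide.

Step 13
Reactants: 10 (5S,6S)-5-bromo-6-ethenyl-2,6-dimethylcyclohex-1-en-1-yl trifluoromethanesulfonate; 17 (R,E)-tert-butyl[(7-iodo-2,6-dimethylhepta-1,6-dien-3-yl)oxy]dimethylsilane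
Product: 19 (5S,6S)-5-bromo-6-[(3E,7R)-7-(tert-butyldimethylsilyloxy)-4,8-dimethylnona-3,8-dien-1-yl]-2,6-dimethylcyclohex-1-en-1-yl trifluoromethanesulfonate, via B-alkyl-9-BBN adduct 18 (not isolated)
Conditions: 9-BBN-H, THF, rt; then 17, PdCl2(dppf) (5 mol%), AsPh3, Cs2CO3, DMF/H2O, rt
Reagents that add atoms: none
Why: Anti-Markovnikov hydroboration of the monosubstituted vinyl group, then B-alkyl Suzuki–Miyaura coupling in which oxidative addition to the alkenyl iodide should outpace that to the hindered enol triflate, with the (E)-geometry retained.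

Step 14
Reactants: 19 (5S,6S)-5-bromo-6-[(3E,7R)-7-(tert-butyldimethylsilyloxy)-4,8-dimethylnona-3,8-dien-1-yl]-2,6-dimethylcyclohex-1-en-1-yl trifluoromethanesulfonate
Product: 20 (9S,10S)-9,10-epoxide of 19
Conditions: 1,2:4,5-di-O-isopropylidene-β-L-erythro-2,3-hexodiulo-2,6-pyranose (30 mol%), 2KHSO5·KHSO4·K2SO4, K2CO3, Bu4NHSO4, MeCN/CH2(OMe)2/aq. buffer pH 10.5, 0 °C
Reagents that add atoms: potassium peroxymonosulfate, [K+].[O-]S(=O)(=O)OO
Why: Shi epoxidation of the electron-rich (E)-trisubstituted alkene through the spiro transition state of the chiral dioxirane, the L-series ketone giving the (9S,10S)-epoxide, while the enol triflate and the silyloxy-flanked 1,1-disubstituted alkene should react more slowly.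

Step 15
Reactants: 21 4-hydroxy-3-methylbenzoic acid
Product: 22 triisopropylsilyl 3-methyl-4-(triisopropylsilyloxy)benzoate
Conditions: i-Pr3SiCl (2.2 equiv), imidazole, DMF, rt
Reagents that add atoms: triisopropylsilyl chloride, CC(C)[Si](Cl)(C(C)C)C(C)C
Why: Silylation of both the phenol and the carboxylic acid in one operation.

Step 16
Reactants: 22 triisopropylsilyl 3-methyl-4-(triisopropylsilyloxy)benzoate
Product: 23 triisopropylsilyl 3-(bromomethyl)-4-(triisopropylsilyloxy)benzoate
Conditions: NBS, AIBN (cat.), PhCF3, 85 °C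
Reagents that add atoms: N-bromosuccinimide, O=C1CCC(=O)N1Br
Why: Wohl–Ziegler radical bromination of the benzylic methyl group.

Step 17
Reactants: 20 (9S,10S)-9,10-epoxide of 19; 23 triisopropylsilyl 3-(bromomethyl)-4-(triisopropylsilyloxy)benzoate
Product: 25 fully silylated seco-acid: the C1-arylmethyl coupling product of 20 carrying the (9S,10S)-epoxide and the (13R)-silyl ether, via benzylic zinc bromide 24 (not isolated)
Conditions: 23, Zn, LiCl, THF, rt; then 20, Pd(PPh3)4 (5 mol%), THF, 50 °C
Reagents that add atoms: none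
Why: LiCl-assisted zinc insertion gives the benzylic zinc reagent, and its Negishi coupling with the enol triflate builds the tetrasubstituted C1=C2 alkene, with the secondary alkyl bromide, silyl ester and epoxide expected to tolerate the mild organozinc.

Step 18
Reactants: 25 fully silylated seco-acid
Product: 26 (13R)-seco-acid with free phenol, free carboxylic acid and (9S,10S)-epoxide
Conditions: Bu4NF, AcOH, THF, 0 °C → rt; aq. NaH2PO4 work-up
Reagents that add atoms: none
Why: Fluoride cleaves the silyl ester, the aryl silyl ether and the secondary silyl ether in one operation, the acetic acid buffer limiting base-induced elimination of the C5 bromide.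

Step 19
Reactants: 26 (13R)-seco-acid
Product: 27 (5S,6S,9S,10S,13S)-macrolactone bearing the 9,10-epoxide and the 13-isopropenyl group
Conditions: PPh3, DIAD, toluene, high dilution with slow addition, 0 °C → rt
Reagents that add atoms: none
Why: Mitsunobu macrolactonisation, in which the carboxylate attacks the alkoxyphosphonium ion at C13 with inversion (R to S) and the more acidic carboxylic acid should react in preference to the phenol.

Step 20
Reactants: 27 (5S,6S,9S,10S,13S)-macrolactone epoxide
Product: 28 (5S,6S,9R,10S,13S)-9-bromo-10-hydroxy macrolactone with the 13-isopropenyl group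
Conditions: Li2NiBr4, THF, 0 °C → rt
Reagents that add atoms: dilithium tetrabromonickelate, [Li+].[Li+].[Ni+2].[Br-].[Br-].[Br-].[Br-]
Why: Soft nucleophilic bromide should open the trisubstituted epoxide by SN2 attack at the less substituted carbon C9 with inversion, turning the (9S,10S)-epoxide into the anti (9R,10S)-bromohydrin.

Step 21
Reactants: 28 (5S,6S,9R,10S,13S)-9-bromo-10-hydroxy macrolactone
Product: 29 bromophycolide A
Conditions: Co(acac)2 (25 mol%), t-BuOOH (25 mol%), Et3SiH, TsBr, n-PrOH/CH2Cl2, rt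
Reagents that add atoms: 4-methylbenzenesulfonyl bromide, Cc1ccc(cc1)S(=O)(=O)Br
Why: Mukaiyama-type hydrogen-atom-transfer hydrobromination, in which the cobalt hydride delivers H to the CH2 terminus of the 1,1-disubstituted alkene and the tertiary radical abstracts bromine from the sulfonyl bromide (Markovnikov), while the hindered tetrasubstituted ring alkene should be left alone.

**Compound list**

1 | 2-methylpent-1-en-3-one | CCC(=O)C(C)=C | starting material
2 | (Z)-triisopropyl[(2-methylpenta-1,3-dien-3-yl)oxy]silane | C=C(C)/C(O[Si](C(C)C)(C(C)C)C(C)C)=C/C | intermediate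
3 | acrolein | C=CC=O | starting material
4 | (1S,5R)-3,5-dimethyl-4-(triisopropylsilyloxy)cyclohex-3-ene-1-carbaldehyde | C[C@@H]1C[C@H](C=O)CC(C)=C1O[Si](C(C)C)(C(C)C)C(C)C | intermediate
5 | (R)-[(2,6-dimethylcyclohex-1-en-1-yl)oxy]triisopropylsilane | C[C@@H]1CCCC(C)=C1O[Si](C(C)C)(C(C)C)C(C)C | intermediate
6 | (R)-2,6-dimethylcyclohex-2-en-1-one | C[C@@H]1CCC=C(C)C1=O | intermediate
7 | (1R,6R)-1-ethenyl-2,6-dimethylcyclohex-2-en-1-ol | C=C[C@]1(O)C(C)=CCC[C@H]1C | intermediate
8 | (2S,3S,6R)-3-bromo-2-ethenyl-2,6-dimethylcyclohexan-1-one | C=C[C@]1(C)[C@@H](Br)CC[C@@H](C)C1=O | intermediate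
9 | potassium (5S,6S)-5-bromo-6-ethenyl-2,6-dimethylcyclohex-1-en-1-olate | C=C[C@]1(C)[C@@H](Br)CCC(C)=C1[O-].[K+] | intermediate (not isolated)
10 | (5S,6S)-5-bromo-6-ethenyl-2,6-dimethylcyclohex-1-en-1-yl trifluoromethanesulfonate | C=C[C@]1(C)[C@@H](Br)CCC(C)=C1OS(=O)(=O)C(F)(F)F | intermediate
11 | pent-4-ynoic acid | C#CCCC(=O)O | starting material
12 | N-methoxy-N-methylpent-4-ynamide | C#CCCC(=O)N(C)OC | intermediate
13 | 2-methylhept-1-en-6-yn-3-one | C#CCCC(=O)C(C)=C | intermediate
14 | (R)-2-methylhept-1-en-6-yn-3-ol | C#CCC[C@@H](O)C(C)=C | intermediate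
15 | (R)-tert-butyldimethyl[(2-methylhept-1-en-6-yn-3-yl)oxy]silane | C#CCC[C@@H](O[Si](C)(C)C(C)(C)C)C(C)=C | intermediate
16 | (E)-alkenyldimethylalane from 15 | C[Al](C)/C=C(\C)CC[C@@H](O[Si](C)(C)C(C)(C)C)C(C)=C | intermediate (not isolated)
17 | (R,E)-tert-butyl[(7-iodo-2,6-dimethylhepta-1,6-dien-3-yl)oxy]dimethylsilane | I/C=C(\C)CC[C@@H](O[Si](C)(C)C(C)(C)C)C(C)=C | intermediate
18 | B-alkyl-9-borabicyclo[3.3.1]nonane from 10 (boron on C8) | B1(C2CCCC1CCC2)CC[C@]3(C)[C@@H](Br)CCC(C)=C3OS(=O)(=O)C(F)(F)F | intermediate (not isolated)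
19 | (5S,6S)-5-bromo-6-[(3E,7R)-7-(tert-butyldimethylsilyloxy)-4,8-dimethylnona-3,8-dien-1-yl]-2,6-dimethylcyclohex-1-en-1-yl trifluoromethanesulfonate | C=C(C)[C@H](O[Si](C)(C)C(C)(C)C)CC/C(C)=C/CC[C@]1(C)[C@@H](Br)CCC(C)=C1OS(=O)(=O)C(F)(F)F | intermediate
20 | (9S,10S)-9,10-epoxide of 19 | C=C(C)[C@H](O[Si](C)(C)C(C)(C)C)CC[C@]2(C)O[C@H]2CC[C@]1(C)[C@@H](Br)CCC(C)=C1OS(=O)(=O)C(F)(F)F | intermediate
21 | 4-hydroxy-3-methylbenzoic acid | Cc1cc(ccc1O)C(=O)O | starting material
22 | triisopropylsilyl 3-methyl-4-(triisopropylsilyloxy)benzoate | Cc1cc(ccc1O[Si](C(C)C)(C(C)C)C(C)C)C(=O)O[Si](C(C)C)(C(C)C)C(C)C | intermediate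
23 | triisopropylsilyl 3-(bromomethyl)-4-(triisopropylsilyloxy)benzoate | BrCc1cc(ccc1O[Si](C(C)C)(C(C)C)C(C)C)C(=O)O[Si](C(C)C)(C(C)C)C(C)C | intermediate
24 | benzylic zinc bromide from 23 | Br[Zn]Cc1cc(ccc1O[Si](C(C)C)(C(C)C)C(C)C)C(=O)O[Si](C(C)C)(C(C)C)C(C)C | intermediate (not isolated)
25 | fully silylated seco-acid (5S,6S,9S,10S,13R) | C=C(C)[C@H](O[Si](C)(C)C(C)(C)C)CC[C@]2(C)O[C@H]2CC[C@]1(C)[C@@H](Br)CCC(C)=C1Cc3cc(ccc3O[Si](C(C)C)(C(C)C)C(C)C)C(=O)O[Si](C(C)C)(C(C)C)C(C)C | intermediate
26 | seco-acid (5S,6S,9S,10S,13R) with free phenol, acid and 13-hydroxyl | C=C(C)[C@H](O)CC[C@]2(C)O[C@H]2CC[C@]1(C)[C@@H](Br)CCC(C)=C1Cc3cc(ccc3O)C(=O)O | intermediate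
27 | (5S,6S,9S,10S,13S)-macrolactone with 9,10-epoxide and 13-isopropenyl group | C=C(C)[C@@H]4CC[C@]2(C)O[C@H]2CC[C@]1(C)[C@@H](Br)CCC(C)=C1Cc3cc(ccc3O)C(=O)O4 | intermediate
28 | (5S,6S,9R,10S,13S)-9-bromo-10-hydroxy macrolactone with 13-isopropenyl group | C=C(C)[C@@H]4CC[C@](C)(O)[C@H](Br)CC[C@]1(C)[C@@H](Br)CCC(C)=C1Cc3cc(ccc3O)C(=O)O4 | intermediate
29 | bromophycolide A | CC1=C2Cc3cc(ccc3O)C(=O)O[C@H](C(C)(C)Br)CC[C@](C)(O)[C@H](Br)CC[C@]2(C)[C@@H](Br)CC1 | target

**Step count and risks**

Total: 21 steps. Longest linear sequence: 14 steps (1–7, 13, 14, 17–21).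

Steps most likely to fail:

Step 6. The bromonium ion may be intercepted by the tertiary hydroxyl group, or the electrophile may attack the migrating vinyl π-bond, instead of the 1,2-shift taking place. The fallback sets out from 6 and returns at 8. HC≡CMgBr with CeCl3 should add to 6 anti to the C2 methyl to give (1S,6R)-1-ethynyl-2,6-dimethylcyclohex-2-en-1-ol F1. NBS then induces the semipinacol shift of the alkynyl group, which is inert to the electrophile, to give (2S,3S,6R)-3-bromo-2-ethynyl-2,6-dimethylcyclohexan-1-one F2. Semihydrogenation (H2, Pd/CaCO3 poisoned with Pb(OAc)2, quinoline) returns 8.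

Step 17. Oxidative addition and transmetalation at the hindered tetrasubstituted enol triflate may be slow, which would leave time for zinc halide to open or rearrange the trisubstituted epoxide. The fallback sets out from 10 and returns at 25 by changing the order of events. Negishi coupling of 10 with 24 under forcing conditions gives triisopropylsilyl 3-{[(5S,6S)-5-bromo-6-ethenyl-2,6-dimethylcyclohex-1-en-1-yl]methyl}-4-(triisopropylsilyloxy)benzoate F3. Hydroboration with 9-BBN-H gives the B-alkyl-9-borabicyclo[3.3.1]nonane adduct of F3 F4, which is coupled with 17 (PdCl2(dppf), AsPh3, Cs2CO3) to the (9E)-alkene analogue of 25 F5. Shi epoxidation with the L-series ketone then gives 25, relying on the bulk of the dioxirane to spare the hindered ring alkene.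

Step 19. Oligomerisation, SN2′ attack or elimination at the allylic carbinol may outcompete closure of the fifteen-membered ring. The fallback sets out from 10, 17 and 23, returns at 27, and closes the ring by C–C coupling instead. Compound F3 (made as above) is desilylated with Bu4NF to 3-{[(5S,6S)-5-bromo-6-ethenyl-2,6-dimethylcyclohex-1-en-1-yl]methyl}-4-hydroxybenzoic acid F6, and 17 is desilylated to (3R,6E)-7-iodo-2,6-dimethylhepta-1,6-dien-3-ol F7. Intermolecular Mitsunobu esterification (PPh3, DIAD) gives, with inversion, the (3S,6E)-7-iodo-2,6-dimethylhepta-1,6-dien-3-yl ester of F6 F8. Treatment with 9-BBN-H (2.2 equiv) gives the C8-boryl O-boryl derivative of F8 F9. Intramolecular B-alkyl Suzuki–Miyaura coupling under high dilution then gives the (9E)-alkene analogue of 27 F10, and Shi epoxidation with the L-series ketone returns 27.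

Further compounds
F1 | step 6 | (1S,6R)-1-ethynyl-2,6-dimethylcyclohex-2-en-1-ol | C#C[C@]1(O)C(C)=CCC[C@H]1C
F2 | step 6 | (2S,3S,6R)-3-bromo-2-ethynyl-2,6-dimethylcyclohexan-1-one | C#C[C@]1(C)[C@@H](Br)CC[C@@H](C)C1=O
F3 | step 17 | triisopropylsilyl 3-{[(5S,6S)-5-bromo-6-ethenyl-2,6-dimethylcyclohex-1-en-1-yl]methyl}-4-(triisopropylsilyloxy)benzoate | C=C[C@]1(C)[C@@H](Br)CCC(C)=C1Cc2cc(ccc2O[Si](C(C)C)(C(C)C)C(C)C)C(=O)O[Si](C(C)C)(C(C)C)C(C)C
F4 | step 17 | B-alkyl-9-borabicyclo[3.3.1]nonane adduct of F3 | B1(C2CCCC1CCC2)CC[C@]3(C)[C@@H](Br)CCC(C)=C3Cc4cc(ccc4O[Si](C(C)C)(C(C)C)C(C)C)C(=O)O[Si](C(C)C)(C(C)C)C(C)C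
F5 | step 17 | (9E)-alkene analogue of 25 | C=C(C)[C@H](O[Si](C)(C)C(C)(C)C)CC/C(C)=C/CC[C@]1(C)[C@@H](Br)CCC(C)=C1Cc2cc(ccc2O[Si](C(C)C)(C(C)C)C(C)C)C(=O)O[Si](C(C)C)(C(C)C)C(C)C
F6 | step 19 | 3-{[(5S,6S)-5-bromo-6-ethenyl-2,6-dimethylcyclohex-1-en-1-yl]methyl}-4-hydroxybenzoic acid | C=C[C@]1(C)[C@@H](Br)CCC(C)=C1Cc2cc(ccc2O)C(=O)O
F7 | step 19 | (3R,6E)-7-iodo-2,6-dimethylhepta-1,6-dien-3-ol | I/C=C(\C)CC[C@@H](O)C(C)=C
F8 | step 19 | (3S,6E)-7-iodo-2,6-dimethylhepta-1,6-dien-3-yl ester of F6 | C=C[C@]1(C)[C@@H](Br)CCC(C)=C1Cc2cc(ccc2O)C(=O)O[C@@H](CC/C(C)=C/I)C(C)=C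
F9 | step 19 | C8-boryl O-boryl derivative of F8 | B1(C2CCCC1CCC2)CC[C@]3(C)[C@@H](Br)CCC(C)=C3Cc4cc(ccc4OB5C6CCCC5CCC6)C(=O)O[C@@H](CC/C(C)=C/I)C(C)=C
F10 | step 19 | (9E)-alkene analogue of 27 | C=C(C)[C@@H]4CC/C(C)=C/CC[C@]1(C)[C@@H](Br)CCC(C)=C1Cc3cc(ccc3O)C(=O)O4
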